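15 d is a long stir for 0.12 mM of catalyst, so the first concern is whether the catalyst finishes well inside that time.

starting material 45 mM; coupling partner 27.0 mM (fed, over 80 min); free catalyst 0.12 mM; time 15 d

    catalyst intermediate C → catalyst intermediate D (k1 = 0.0256 /s)
    starting material + free catalyst ⇌ catalyst intermediate A (K2 = 23.6 /M, k2 = 0.238 /M/s)
    catalyst intermediate D → free catalyst + product (k3 = 0.0536 /s)
    catalyst intermediate A → catalyst intermediate B (k4 = 0.895 /s)
    coupling partner + catalyst intermediate B → catalyst intermediate C (k5 = 0.529 /M/s)

- the reaction counts as stopped when no species that holds the starting material changes by six tenths of a point or more over the second half of the time
- run time (flask): 15 d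

- at 15 d, what has stopped the reaction, if anything has (it is still moving / forward and back rates have come level / all of the starting material has reacted / no working catalyst is left / the coupling partner has run out first)
- part of the starting material gone at 15 d
- the product standing at 15 d, as a percentage of the starting material charged

Which charge ends first? Each turn of the cycle takes one starting material and one coupling partner, and the charge holds less partner than starting material. So the coupling partner is the limiting reagent, and product can reach 60.0%.

Does the catalyst get there in time? One turn is a chain of waits. Catalyst intermediate A goes forward at 0.895 /s, faster than it falls back at 0.0101 /s, so the way back is dropped. With [starting material] taken at its lowest, 18.0 mM, the fixed waits add up to 292 s. The wait for partner is one over 0.529 /M/s times [coupling partner].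

[coupling partner] therefore falls at [catalyst] divided by the sum of the waits, and this rate integrates in closed form. The partner clock is the time to take the partner from its full charge to a hundredth of it. It is about the 225 turns times the fixed waits, 0.761 d, plus ln(100) over 0.529 /M/s times [catalyst], 0.840 d. That makes 1.60 d, and the feed of 80 min is short against it.

The run time is about ten times the clock. This reckoning therefore commits to 60.0% product, with conversion higher by the 0.267% held on the catalyst.

The forecast says the coupling partner has run out first, with conversion 60.27% and product 60%, the partner “used up within a day or so”.

The flask gives the coupling partner has run out first, with conversion 60.3% and product 60.0%.

In the flask the clock of 1.60 d stands far below 15 d, and product is at 60.0% after 3.00 d, with catalyst intermediate B at 100% of the catalyst after 7.50 d. The neighbour with 6.8 mM of partner has a clock of 0.950 d, again short, and stands at 15.1% product.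

The numbers are made up, and the outcome is calculated.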